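(Readings and results stem from a simulated flask with made-up constants, and the scatter is random.)

The closed, stirred vessel held substrate at constant volume and temperature, and I had one earlier run, the midnight run, to reckon from.

| flask | substrate | remark | time |
|---|---|---|---|
| midnight | 2.7 M | run made earlier |  |
| flask | 1.9 M |  | 12 d |

midnight run (percent of the substrate charged)

| time / d | ring / % | side product / % |
|---|---|---|
| 1.25 | 61 | 16 |
| 3.00 | 61 | 26 |
| 4.00 | 56 | 27 |
| 6.00 | 54 | 28 |
| 8.00 | 55 | 38 |
| 10.0 | 52 | 38 |

(readings scatter by 2 percentage points)

- concentration of ring at 12 d, in M
- concentration of side product at 12 d, in M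

- percent here means substrate units held: one side product counts as two
- the analysis behind the earlier runs scatters by 2 percentage points, standard deviation

Reading down the midnight table, ring already stood at 61 % in the first row, at 1.25 d, much sooner than the 12 d asked. From the first row to the second, side product rose 10 percentage points in 1.75 d while ring held still. From the second row to the last, it rose 12 points in 7.00 d while ring fell 9 points, so the later pace was slower than the early one.

I therefore took ring as the resting state, drained slowly by a step I assumed needs two partners. At equal fractions of the charge, such a step moves those fractions at a pace in proportion to the charge, so I scaled the days by the clock ratio, the new flask's charge over the midnight charge, 0.704. The asked 12 d then counted as 8.45 d of midnight time, between the rows at 8.00 d and 10.0 d. Their means gave me ring at 53.5 % and side product at 38.0 %, or 1.02 M and 0.361 M.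

The forecast differed from my reckoning, at 1.07 M ring and 0.26 M side product, resting on “second-order dimerisation of free substrate”.

The new flask gave 1.04 M ring and 0.335 M side product, which is 54.7 % and 35.3 % of the charge.

    substrate ⇌ ring (K = 13.0, k = 8.70 × 10⁻⁴ /min)
    2 substrate ⇌ open dimer (K = 5.10 /M, k = 3.40 × 10⁻⁵ /M/min)
    substrate + ring → side product (k = 1.20 × 10⁻⁴ /M/min)

Open dimer held 6.28 % of that flask's charge at 12.0 d. Read at 5.0 d, the same flask stood by the clock ratio 0.704 at 3.52 d of midnight time, between the rows at 3.00 d and 4.00 d. Those rows average 26.5 % side product and 58.5 % ring, and the flask held 24.2 % side product and 64.9 % ring.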